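(The data are calculated on assumed constants; scatter was added.)

If I follow one E through a flask of L, it comes to two forks: it turns L into D and lives on, or it meets a second E and goes to J. Charge half the E and each E finds a partner correspondingly less often, but each L turned takes twice as long, so the chance of losing an E per L turned stays the same. Two flasks with the same L charged should therefore pass through the same states at different speeds.

| setting | theta | gamma | delta | flask |
|---|---|---|---|---|
| L | 14 mM | 22 mM | 10 mM | 10 mM |
| E | 0.022 mol% | 0.022 mol% | 0.011 mol% | 0.022 mol% |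
| remark | run made earlier | run made earlier | run made earlier |  |

| run | time / min | D / % | L / % |
|---|---|---|---|
| theta | 2.50 | 1.9 | 98.4 |
| theta | 8.00 | 4.9 | 94.9 |
| theta | 15.0 | 7.6 | 92.3 |
| theta | 20.0 | 9.1 | 91.4 |
| theta | 30.0 | 11.1 | 88.3 |
| theta | 40.0 | 12.9 | 87.2 |
| theta | 50.0 | 15.0 | 85.8 |
| gamma | 4.00 | 1.6 | 98.2 |
| gamma | 6.00 | 2.2 | 97.7 |
| gamma | 10.0 | 3.2 | 97.1 |
| gamma | 15.0 | 4.6 | 96.0 |
| gamma | 20.0 | 4.4 | 94.7 |
| gamma | 30.0 | 6.9 | 94.1 |
| gamma | 50.0 | 8.0 | 92.0 |
| delta | 10.0 | 4.7 | 95.9 |
| delta | 20.0 | 7.8 | 91.8 |
| delta | 30.0 | 11.0 | 89.8 |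
| delta | 40.0 | 12.5 | 86.9 |
| delta | 50.0 | 15.0 | 85.6 |

(each reading ± 0.3 percentage points)

- factor on the rate of making D when 50 % of the L are converted if E is charged twice over
- factor on the rate when 50 % of the L are converted if E is charged at 0.004 mol% instead

- what may be going on: L + E -> D + E; 2 E -> J

Between this flask and delta, both charged with 10 mM of L, the speeds differ by 2.00: I call this the clock factor, the ratio of the two E loadings. Delta reads D at 15.0 % after 50.0 min, so I expect this flask to stand there at 25.0 min. Rates at equal conversion go with the same ratio, so I commit to 2 for doubling and 0.182 for the lower loading.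

The weak link is the pairing of two E: the rule asks that, with the same L charged, the loss of rate in time goes with the E charged. So I compare D made in the first 20.0 min with D made in the last 20.0 min of 50.0 min. The rate falls by a factor of 1.95 in delta, with 1.10 µM of E, and 4.00 in gamma, with 4.84 µM. Gamma's fall is larger, though these are rough readings and gamma also starts with 22 mM of L against delta's 10 mM, so this is a hint and no proof.

The forecast gives 2 and 0.18, holding that the share of E left at 50 % conversion is “the same for any charge”.

The flask gives 2.00 and 0.182. At 50 % conversion, reached after 5.85 h, 96.7 % of the catalyst in this flask is J, and D forms at 0.00464 mM min⁻¹.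

    L + E → D + E, rate k1*[L]*[E]/(1 + ([L]/Km1) + ([L]/Ksi1)^2) (6.73 mM, 3.92 mM, k = 725 M⁻¹ s⁻¹)
    2 E → J (k = 320 M⁻¹ s⁻¹)

The clock factor of 2.00 carries delta's 50.0 min to 25.0 min in this flask, where D stands at 15.0 %, and delta read 15.0 %.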